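Time in these catalysed flasks can be counted in turnovers: how many times each catalyst has made target. Here the catalyst turns starting material into target, and the target is read in percent of the starting material and other conformer together charged.

| setting | gamma | beta | theta | epsilon | winter | summer | midnight | spring | noon |
|---|---|---|---|---|---|---|---|---|---|
| starting material | 9.9 mM | 19 mM | 24 mM | 20 mM | 10 mM | 20 mM | 20 mM | 30 mM | 30 mM |
| other conformer | 2 mM | 2 mM | 2 mM | 2 mM | 2.00 mM | 8.00 mM | 2.00 mM | 4.00 mM | 8.00 mM |
| catalyst | 40 µM | 40 µM | 40 µM | 28 µM | 40 µM | 80 µM | 40 µM | 120 µM | 12 µM |
| remark | run made earlier | run made earlier | run made earlier | run made earlier |  |  |  |  |  |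
| time |  |  |  |  | 25 h | 25 h | 25 h | 25 h | 25 h |

- gamma (time / h: target / %, starting material / %): 4.00: 14.7, 52.9; 8.00: 23.1, 34.0; 10.0: 26.3, 27.5; 15.0: 31.3, 18.3; 20.0: 34.6, 12.7
- beta (time / h: target / %, starting material / %): 1.50: 6.4, 75.8; 4.00: 15.3, 56.2; 8.00: 24.6, 36.0; 12.0: 30.5, 24.1; 20.0: 37.4, 14.1
- theta (time / h: target / %, starting material / %): 4.00: 15.2, 57.2; 8.00: 24.6, 36.2; 10.0: 28.4, 30.2; 15.0: 34.2, 19.5; 20.0: 37.7, 13.6
- epsilon (time / h: target / %, starting material / %): 4.00: 11.1, 60.2; 8.00: 18.7, 41.0; 10.0: 20.8, 34.3; 15.0: 26.4, 23.4; 20.0: 29.4, 17.7

(readings scatter by 0.3 percentage points)

- in a conversion other conformer counts as not yet reacted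

- ranking by amount of target, in percent of the starting material and other conformer together charged, from high to low, at 25 h (winter / summer / midnight / spring / noon)
- the same order at 8.0 d (winter / summer / midnight / spring / noon)
- the amount of target, in percent of the starting material and other conformer together charged of the flask you put first, at 25 h
- the amount of target, in percent of the starting material and other conformer together charged of the flask you put last, at 25 h

Take the beta run up to its first reading. Dividing the target made by the time, the mean starting material and [catalyst] gives 1280 /M/h. This is the quantity I carry, the turnover constant: turnovers per hour for each catalyst, per unit of [starting material]. Multiplied by [catalyst], it is a pseudo-first-order rate constant for making target.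

The second way uses another flask, with less catalyst than the beta run. The epsilon run, at 28 µM, gives 1310 /M/h up to its first reading. The two agree within the scatter, so early in these two runs target is made in proportion to [catalyst], and I trust the constant.

A late window of the beta run parts from them, giving 1130 /M/h, which is lower. I take this window to be the one that cheats. It starts with target at 30.5% against starting material at 24.1%, so what it reads is a net gain, and a drain on target counts against it. I do not separate such a drain from a tiring catalyst here, and I keep the early value.

For noon I scale the epsilon run by catalyst and by the share of starting material in the charge, then add the last hours at the epsilon run's final starting material. That gives my own figure of 12.1%. It is an estimate, and I expect noon to stand above it, since noon's rate constant for making target, 0.0154 /h, is smaller than the 0.0358 /h of the epsilon run, so noon should use its starting material more slowly.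

The forecast gives spring > summer > midnight > winter > noon at 25 h and spring > summer > midnight > winter > noon at 8.0 d, with 65% at the top and 13.3% at the bottom, which stands above my figure. On the sag in its rate constants it says: “This suggests slow catalyst death”.

The flask gives spring > summer > midnight > winter > noon at 25 h, with 60.0% for spring and 16.1% for noon. At 8.0 d it gives spring > midnight > winter > summer > noon, so the forecast and the flask part there over summer.

    starting material ⇌ other conformer (K = 0.0896, k = 0.00976 /h)
    starting material + catalyst → catalyst + target (k = 1350 /M/h)
    catalyst + other conformer → catalyst + isomer of the product A (k = 9570 /M/h)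
    target + catalyst ⇌ isomer of the product B + catalyst, rate k4*[catalyst]*[target] forward; the back reaction follows from the equilibrium constant (K = 0.130, k = 184 /M/h)
    starting material ⇌ dormant form (K = 2.30, k = 0.0668 /h)

Noon's 16.1%, divided by the turnover constant, [catalyst] and 25 h, asks for a mean starting material of 41.9%, which lies between its charged 78.9% and its final 22.0%. Now read the same flask earlier, at 10 h, where starting material stands at 41.7%. The mean of that value and the charged share, times the time, the constant and [catalyst], gives 9.28%. That neighbouring flask holds 9.30% of target.

Readings and results are calculated from invented constants; scatter was added.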